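The numbers in the tables were computed for an exercise; noise was put on by code.

Answer 4 questions with one number.

| flask | starting material | protic impurity | temperature | remark | time |
|---|---|---|---|---|---|
| Tuesday's | 2.7 M | 0.095 M | −25 °C | run made earlier |  |
| Thursday's | 1.9 M | 0.048 M | 0 °C | run made earlier |  |
| delta | 1.9 M | 0.0950 M | 0 °C |  | 8.0 h |
| eta | 1.9 M | 0.0950 M | −20 °C |  | 8.0 h |
| theta | 1.9 M | 0.0950 M | 20 °C |  | 8.0 h |

| Tuesday's: time / h | Tuesday's: target / % | Thursday's: time / h | Thursday's: target / % |
|---|---|---|---|
| 1.50 | 27.5 | 0.833 | 40.2 |
| 5.00 | 51.2 | 2.50 | 29.1 |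
| 10.0 | 58.2 | 4.00 | 23.8 |
| 20.0 | 55.6 | 6.00 | 20.0 |

(standard deviation of a reading: 0.5 percentage points)

1. which flask leads in amount of target, in percent of the starting material charged ("all alike" within 1.5 percentage points) (delta / eta / theta / all alike)
2. how much target is there at the end, in percent of the starting material charged: delta
3. how much target is there at the end, in percent of the starting material charged: eta
4. how much target is there at the end, in percent of the starting material charged: theta

- in percentages every species weighs as the starting material in it: one target counts as two

Target rises and then sinks in Tuesday's run, and Thursday's readings sink throughout, so measure each flask's time in peaks, taking the time of the highest reading as the peak. Tuesday's run reads highest at 10.0 h, Thursday's at its first reading, 0.833 h. One target takes two of starting material, so assume the clock runs with the charge and form peak time times concentration: 1620 M·min at −25 °C, 95.0 M·min at 0 °C, a factor of 17.1, spread evenly in logarithm over the degrees. Define N, a Damköhler number: asked time times concentration over that product at the flask's temperature. Delta gets 9.60, eta 0.993, theta 92.9. So eta stops near its peak, and theta lies further past its peak than delta.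

Thursday's last readings, at N up to 7.20, fall as one over N to the power 0.429. Test one number: that slope takes Tuesday's 55.6% at N 2.00 to 46.7% at N 3.00, yet Thursday's run holds less than that, 29.1%. So N gives these two runs no common height. Interpolating the two highest readings over temperature, I put eta at 54.6%. The slope puts delta at 17.7% and theta at 6.68%, with their 0.0950 M of protic impurity against Thursday's 0.048 M unpriced.

The forecast gives delta 15% (7% to 21%), eta 49% (40% to 56%), theta 10% (3% to 18%), and names eta as the leader: “Theta is faster and warmer, so it sits at a lower plateau”. My delta and eta stand higher than its figures, my theta lower, and eta leads in my reckoning too.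

The flasks give 18.3% in delta, 51.3% in eta and 2.56% in theta, so eta leads.

    2 starting material ⇌ target (K = 0.710 M⁻¹, k = 1.90 × 10⁻⁴ M⁻¹ s⁻¹, Ea = 58.0 kJ mol⁻¹, ΔH = −30.0 kJ mol⁻¹)
    target ⇌ isomer of the product (K = 0.870, k = 9.30 × 10⁻⁵ s⁻¹, Ea = 79.0 kJ mol⁻¹, ΔH = −16.0 kJ mol⁻¹)
    starting material + protic impurity → quenched substrate (k = 3.60 × 10⁻⁴ M⁻¹ s⁻¹, Ea = 56.0 kJ mol⁻¹)
    starting material + target → side product (k = 4.60 × 10⁻⁵ M⁻¹ s⁻¹, Ea = 71.0 kJ mol⁻¹)
    (constants at 0 °C)

The numbers part on theta: its N is 12.9 times that of Thursday's last reading, and both my 6.68% and the forecast's 10% lie above 2.56%. Now read delta at 20 h instead, nothing else changed. N rises from 9.60 to 24.0, and the slope gives 11.9%. That flask holds 11.5% of target.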